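**Plan**
- Retrosynthesis: the 7-O–ethyl bond is cut last; ring A is then cut at C8–C8a, C7–C8, C5–C6 and C4a–C5 (chromone numbering), leaving 2-(2-diazoacetyl)-6-icosyl-4H-pyran-4-one and ethoxyacetylene.
- The diazo ketone goes back to 6-icosyl-4-pyranone-2-carboxylic acid, the pyranone ring to a linear 2,4,6-triketo ester (oxalate Claisen), and the chain to a C–C alkylation of the acetylacetone dianion with a C19 bromide.
- Forward order: chain joined first, pyranone ring second, ring A third (benzannulation), de-ethylation last.
- Enabling feature: ring A carries oxygen at C5 and C7 (meta) and is fused to the pyranone at C4a=C8a, so C4a=C8a–C8=C5(=O) is a vinylketene and C6≡C7–O an alkoxyalkyne.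
- Stereochemistry: the target has no stereocenter and no stereogenic double bond, so nothing has to be set.

Key step: step 5

Assumption: ethoxyacetylene is used as its commercial solution in hexanes, and diazomethane is freshly generated as an ethereal solution from N-methyl-N-nitroso-p-toluenesulfonamide.

**Route**

Step 1
Reactants: 1 acetylacetone; 2 1-bromononadecane
Product: 3 tetracosane-2,4-dione
Conditions: 1 (1.4 equiv), LiN(iPr)2 (2.1 equiv per 1), THF, 0 °C; then 2, THF, 0 °C to rt; 1 M HCl
Reagents that add atoms: none
Why: In this γ-alkylation of a 1,3-diketone dianion, the terminal carbanion is the more basic site and should displace the primary bromide by SN2, while the enolate that remains shields the product from a second alkylation.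

Step 2
Reactants: 3 tetracosane-2,4-dione; 4 diethyl oxalate
Product: 6 ethyl 6-icosyl-4-oxo-4H-pyran-2-carboxylate, via triketo ester 5 (not isolated)
Conditions: NaOEt (2.5 equiv), EtOH/THF, 0 to 50 °C; then conc. HCl, EtOH, reflux
Reagents that add atoms: none
Why: A crossed Claisen condensation of the non-enolisable oxalate at the less hindered methyl terminus of 3 is driven by deprotonation of the triketo ester, and acid then cyclodehydrates the 1,3,5-tricarbonyl unit to the 4-pyranone, as in the classical preparation of 6-substituted comanic esters from acylacetones.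

Step 3
Reactants: 6 ethyl 6-icosyl-4-oxo-4H-pyran-2-carboxylate
Product: 7 6-icosyl-4-oxo-4H-pyran-2-carboxylic acid
Conditions: conc. HCl/AcOH (1:2), 100 °C; dilute with H2O
Reagents that add atoms: water, O
Why: Acid-catalysed ester hydrolysis is chosen because hydroxide can open 4-pyranones by conjugate addition at C2 or C6, whereas the protonated pyranone is inert and the lipophilic acid should precipitate on dilution.

Step 4
Reactants: 7 6-icosyl-4-oxo-4H-pyran-2-carboxylic acid
Product: 9 2-(2-diazoacetyl)-6-icosyl-4H-pyran-4-one, via acid chloride 8 (not isolated)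
Conditions: (COCl)2 (1.2 equiv), DMF (cat.), CH2Cl2, 0 °C to rt; evaporate; then CH2N2 (4 equiv), Et2O/CH2Cl2, 0 °C, dark
Reagents that add atoms: diazomethane, C=[N+]=[N-]; oxalyl chloride, O=C(Cl)C(Cl)=O (chlorine of intermediate 8 only)
Why: Vilsmeier-catalysed acid chloride formation followed by acylation of diazomethane (first stage of the Arndt–Eistert sequence) should be clean because 8 has no α-hydrogen and cannot form a ketene, and the excess diazomethane removes HCl as chloromethane so that no chloromethyl ketone forms.

Step 5
Reactants: 9 2-(2-diazoacetyl)-6-icosyl-4H-pyran-4-one; 10 ethoxyacetylene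
Product: 15 7-ethoxy-5-hydroxy-2-icosyl-4H-chromen-4-one, via pyranonylketene 11 (not isolated), via cyclobutenone 12 (not isolated), via dienylketene 13 (not isolated), via dienone tautomer 14 (not isolated)
Conditions: 10 (3 equiv), ClCH2CH2Cl, hν (365 nm, Pyrex), rt; then 80 °C, sealed tube
Reagents that add atoms: none
Why: Light absorbed by the diazocarbonyl band expels N2 with 1,2-shift of the pyranonyl group (Wolff rearrangement, forming C8–C8a) to give ketene 11, which undergoes [2+2] cycloaddition with 10 (C5–C6 and C7–C8) to cyclobutenone 12; reversible four-electron electrocyclic opening of 12 gives dienylketene 13, whose ketene carbon closes onto the pyranone C3–H by six-electron electrocyclization (C4a–C5) to dienone 14, and enolization delivers phenol 15. The closest known reaction type is the Danheiser benzannulation in its photochemical Wolff form, established for aryl and heteroaryl diazomethyl ketones with alkoxy and siloxy alkynes. Ring A, the only ring formed, is closed by the six-electron electrocyclization, with the 5-hydroxyl arising from the ketene carbonyl and the 7-ethoxy group from the alkyne. No stereocenter is created, since C4 of 12 and C4a of 14 are transient and lost on aromatization. The regiochemistry required (ethoxy meta to the new hydroxyl) follows from the polarity match of the nucleophilic unsubstituted alkyne carbon with the electrophilic ketene carbonyl carbon, and only C3 of the pyranone flanks the ketene-bearing C2, so a single site of closure exists. Irradiation at 365 nm addresses the diazo ketone rather than the pyranone band near 250 nm, and the hydrogen-bonded 5-hydroxyl of 15 should be a poor trap for ketene 11.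

Step 6
Reactants: 15 7-ethoxy-5-hydroxy-2-icosyl-4H-chromen-4-one
Product: 16 5,7-dihydroxy-2-icosyl-4H-chromen-4-one
Conditions: BBr3 (4 equiv), CH2Cl2, −78 °C to rt; then H2O
Reagents that add atoms: none
Why: Lewis acid dealkylation of an aryl alkyl ether, in which the oxonium–borate adduct loses bromoethane by bromide attack at the ethyl carbon; the chelated 5-hydroxyl and the pyranone carbonyl only bind boron until hydrolysis, and the saturated chain is inert.

**Compound list**

1 | acetylacetone (pentane-2,4-dione) | CC(=O)CC(C)=O | starting material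
2 | 1-bromononadecane | CCCCCCCCCCCCCCCCCCCBr | starting material
3 | tetracosane-2,4-dione | CCCCCCCCCCCCCCCCCCCCC(=O)CC(C)=O | intermediate
4 | diethyl oxalate | CCOC(=O)C(=O)OCC | starting material
5 | ethyl 2,4,6-trioxohexacosanoate (triketo ester, formed in the flask in step 2) | CCCCCCCCCCCCCCCCCCCCC(=O)CC(=O)CC(=O)C(=O)OCC | intermediate
6 | ethyl 6-icosyl-4-oxo-4H-pyran-2-carboxylate | CCCCCCCCCCCCCCCCCCCCc1cc(=O)cc(C(=O)OCC)o1 | intermediate
7 | 6-icosyl-4-oxo-4H-pyran-2-carboxylic acid | CCCCCCCCCCCCCCCCCCCCc1cc(=O)cc(C(=O)O)o1 | intermediate
8 | 6-icosyl-4-oxo-4H-pyran-2-carbonyl chloride (acid chloride, formed in the flask in step 4) | CCCCCCCCCCCCCCCCCCCCc1cc(=O)cc(C(=O)Cl)o1 | intermediate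
9 | 2-(2-diazoacetyl)-6-icosyl-4H-pyran-4-one | CCCCCCCCCCCCCCCCCCCCc1cc(=O)cc(C(=O)C=[N+]=[N-])o1 | intermediate
10 | ethoxyacetylene (ethyl ethynyl ether) | CCOC#C | starting material
11 | 6-icosyl-2-(2-oxoethenyl)-4H-pyran-4-one (pyranonylketene, formed in the flask in step 5) | CCCCCCCCCCCCCCCCCCCCc1cc(=O)cc(C=C=O)o1 | intermediate
12 | 3-ethoxy-4-(6-icosyl-4-oxo-4H-pyran-2-yl)cyclobut-2-en-1-one (racemic cyclobutenone, formed in the flask in step 5) | CCCCCCCCCCCCCCCCCCCCc1cc(=O)cc(C2C(OCC)=CC2=O)o1 | intermediate
13 | (3E)-3-ethoxy-4-(6-icosyl-4-oxo-4H-pyran-2-yl)buta-1,3-dien-1-one (dienylketene with the pyranonyl group cis to the ketene arm, formed in the flask in step 5) | CCCCCCCCCCCCCCCCCCCCc1cc(=O)cc(/C=C(/OCC)C=C=O)o1 | intermediate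
14 | 7-ethoxy-2-icosyl-4aH-chromene-4,5-dione (racemic dienone tautomer, formed in the flask in step 5) | CCCCCCCCCCCCCCCCCCCCC1=CC(=O)C2C(=O)C=C(OCC)C=C2O1 | intermediate
15 | 7-ethoxy-5-hydroxy-2-icosyl-4H-chromen-4-one | CCCCCCCCCCCCCCCCCCCCc1cc(=O)c2c(O)cc(OCC)cc2o1 | intermediate
16 | 5,7-dihydroxy-2-icosyl-4H-chromen-4-one (CNP0268388.0) | CCCCCCCCCCCCCCCCCCCCc1cc(=O)c2c(O)cc(O)cc2o1 | target

**Summary**

Total step count: 6. Longest linear sequence: 6 steps (from acetylacetone and 1-bromononadecane; diethyl oxalate and ethoxyacetylene enter as purchased reagents).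

Steps most likely to fail:

1. Step 5. The pyranone chromophore may undergo its own photoisomerization, the ketene may dimerize or be captured by the phenol formed, or the sequence may stall at the cyclobutenone because closure onto the pyranone carbon is slow. The fallback generates the same ketene without light; it sets out from 9 and returns to the route at 12, which is then taken to 15. Wolff rearrangement of 9 catalysed by PhCO2Ag with Et3N in aqueous THF should give, through ketene 11 and water, (6-icosyl-4-oxo-4H-pyran-2-yl)acetic acid F1, which is kept cold and converted at once with (COCl)2 and catalytic DMF into (6-icosyl-4-oxo-4H-pyran-2-yl)acetyl chloride F2. Slow addition of Et3N to F2 and 10 in CH2Cl2 in the dark should form ketene 11 by dehydrochlorination and trap it as cyclobutenone 12, which is isolated here and heated in toluene at 80 to 110 °C to give 15.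

2. Step 4. The chlorinating agent may activate the pyranone carbonyl oxygen (chloropyrylium formation), diazomethane may add as a dipole to the electron-poor pyranone double bond, or HCl may be captured to give the chloromethyl ketone. The fallback avoids both the acid chloride and diazomethane by diazo transfer to a methyl ketone; it sets out from 3 and returns at 9. Claisen condensation of 3 with methyl 2,2-dimethoxypropanoate (NaH, MeOCH2CH2OMe, reflux) should give 2,2-dimethoxyheptacosane-3,5,7-trione F3. Aqueous HCl in AcOH should close the pyranone and unmask the ketone to give 2-acetyl-6-icosyl-4H-pyran-4-one F4. LiN(SiMe3)2 and CF3CO2CH2CF3 in THF at −78 °C should then give 4,4,4-trifluoro-1-(6-icosyl-4-oxo-4H-pyran-2-yl)butane-1,3-dione F5, and treatment with MeSO2N3, Et3N and H2O in MeCN (detrifluoroacetylative diazo transfer) should deliver 9.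

3. Step 2. Acylation may occur at the C5 methylene or at oxygen instead of the C1 methyl, or ethoxide may cleave the diketone by retro-Claisen reaction, giving regioisomeric pyranones or loss of the chain. The fallback reverses the order of bond formation so that the oxalate condensation is done on the symmetrical diketone; it sets out from 1, 4 and 2 and returns at 5. Condensation of 1 with 4 (NaOEt, EtOH) should give ethyl 2,4,6-trioxoheptanoate F6. Its trianion (LiN(iPr)2, 3.1 equiv, THF, −78 to 0 °C) should be alkylated by 2 at the terminal, most basic carbanion to give triketo ester 5, which is cyclized with conc. HCl in EtOH as in step 2 to give 6.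

**Further compounds**

F1 | step 5 | (6-icosyl-4-oxo-4H-pyran-2-yl)acetic acid | CCCCCCCCCCCCCCCCCCCCc1cc(=O)cc(CC(=O)O)o1
F2 | step 5 | (6-icosyl-4-oxo-4H-pyran-2-yl)acetyl chloride | CCCCCCCCCCCCCCCCCCCCc1cc(=O)cc(CC(=O)Cl)o1
F3 | step 4 | 2,2-dimethoxyheptacosane-3,5,7-trione | CCCCCCCCCCCCCCCCCCCCC(=O)CC(=O)CC(=O)C(C)(OC)OC
F4 | step 4 | 2-acetyl-6-icosyl-4H-pyran-4-one | CCCCCCCCCCCCCCCCCCCCc1cc(=O)cc(C(C)=O)o1
F5 | step 4 | 4,4,4-trifluoro-1-(6-icosyl-4-oxo-4H-pyran-2-yl)butane-1,3-dione | CCCCCCCCCCCCCCCCCCCCc1cc(=O)cc(C(=O)CC(=O)C(F)(F)F)o1
F6 | step 2 | ethyl 2,4,6-trioxoheptanoate | CC(=O)CC(=O)CC(=O)C(=O)OCC
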